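**Retrosynthetic overview**

1. Target 44 ⇐ O8 acylation of alcohol 36 with the (S)-acid chloride 42; 36 ⇐ α-methylenation and 6,12-lactonisation (ring C) after C7 alkylation and C8 reduction of ketone 25.
2. 25 ⇐ anionic oxy-Cope ring expansion of bridged carbinol 22. The feature used: inside the ten-membered ring C1–C10, C5–C6 lies between the C3=C4 enoate and the oxygenated C7–C8 unit, so the ring maps onto the 1,5-diene C5=C4–C3–C8–C7=C6, with the C5–O–C10 ether (rings A and B) already in place.
3. 22 ⇐ ketone 14 (2-oxabicyclo[3.2.2]non-3-ene) plus a lithium alkoxyacetylide, then Z-selective semihydrogenation; 14 ⇐ cis-1,4-disubstituted cyclohexanone 7 by ester formylation and alkoxide addition–elimination; 7 ⇐ (S)-3-hydroxy-3-methylcyclohexanone 3 ⇐ enone 1.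
4. Ring order: cyclohexane (from 1) → ring A bridge (step 6) → ten-membered carbocycle and ring B together (step 11) → lactone ring C (step 15).

Key step: step 11

Remarks. Atoms carry the germacrane numbers: C10 is the methyl-bearing ether carbon, C1 and C2 its CH2CH2 arm, C3=C4 the ring alkene with ester carbon C15 on C4, C5 the ether CH, C6 the lactone O–CH, C7 the lactone CH, C8 the acyloxy CH, C9 the CH2, C11/C12 the lactone α-carbon and carbonyl. Ring A is O–C5–C4–C3–C2–C1–C10, ring B is O–C5–C6–C7–C8–C9–C10, ring C is the γ-lactone. Assumption: in step 1 the enantiomer of the bisphosphine is chosen that gives the S tertiary centre; C10 then controls every later ring stereocentre. The required cyclohexanone carries the carbinol carbon β to the ketone (a 3-hydroxy-3-methylcyclohexanone), because C10 and C3 must be 1,4-related in the six-membered ring for the three-atom bridge to form.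

**Route**

Step 1
Reactants: 1 3-methylcyclohex-2-en-1-one
Product: 3 (S)-3-hydroxy-3-methylcyclohexan-1-one, via boronate 2 (not isolated)
Conditions: B2pin2, Cu(MeCN)4PF6 (5 mol%), QuinoxP* (6 mol%), LiOtBu (10 mol%), DMSO, rt; then NaBO3·4H2O, THF/H2O, rt
Reagents that add atoms: sodium perborate, [Na+].[Na+].O[B-]1(O)OO[B-](O)(O)OO1 (hydroxyl oxygen)
Why: Copper-catalysed asymmetric conjugate borylation of a β,β-disubstituted enone sets C10 through face-selective addition of the chiral bisphosphine–copper boryl complex, and perborate oxidation of the C–B bond with retention should give the tertiary aldol without dehydration.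

Step 2
Reactants: 3 (S)-3-hydroxy-3-methylcyclohexan-1-one
Product: 4 (S)-3-methyl-3-(triethylsilyloxy)cyclohexan-1-one
Conditions: Et3SiOTf, 2,6-lutidine, CH2Cl2, −78 °C
Reagents that add atoms: triethylsilyl trifluoromethanesulfonate, CC[Si](CC)(CC)OS(=O)(=O)C(F)(F)F
Why: Silylation with a silyl triflate protects the tertiary alcohol so that later enolate chemistry cannot trigger retro-aldol cleavage; no stereocentre is touched.

Step 3
Reactants: 4 (S)-3-methyl-3-(triethylsilyloxy)cyclohexan-1-one; 5 methyl bromoacetate
Product: 7 methyl 2-[(1S,4S)-4-methyl-2-oxo-4-(triethylsilyloxy)cyclohexyl]acetate (cis isomer), via lithium enolate 6 (not isolated)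
Conditions: LiN(iPr)2, THF, −78 °C; 5, DMPU, −78 → −30 °C; then DBU (cat.), CH2Cl2, rt; chromatography, trans isomer re-equilibrated
Reagents that add atoms: none
Why: Kinetic enolate alkylation takes place at the CH2 remote from the quaternary carbon (C3), and because C3 stays epimerisable next to the ketone, base equilibration should favour the cis isomer (ester arm equatorial, silyloxy axial, methyl equatorial) that alone can be bridged.

Step 4
Reactants: 7 methyl 2-[(1S,4S)-4-methyl-2-oxo-4-(triethylsilyloxy)cyclohexyl]acetate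
Product: 8 methyl 2-[(6S,9S)-9-methyl-9-(triethylsilyloxy)-1,4-dioxaspiro[4.5]decan-6-yl]acetate
Conditions: (Me3SiOCH2)2, Me3SiOTf (cat.), CH2Cl2, −78 → −20 °C
Reagents that add atoms: 1,2-bis(trimethylsilyloxy)ethane, C[Si](C)(C)OCCO[Si](C)(C)C
Why: Aprotic silyl-triflate-catalysed ketal formation masks C8, since a free ketone would be enolised before the ester, would close onto the formyl carbon to a furan and would suffer β-elimination under the alkoxide conditions of step 6.

Step 5
Reactants: 8 methyl 2-[(6S,9S)-9-methyl-9-(triethylsilyloxy)-1,4-dioxaspiro[4.5]decan-6-yl]acetate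
Product: 11 methyl 2-[(6S,9S)-9-methyl-9-(triethylsilyloxy)-1,4-dioxaspiro[4.5]decan-6-yl]-3-(4-methylphenylsulfonyloxy)prop-2-enoate (E/Z mixture), via lithium ester enolate 9 (not isolated), via hydroxymethylene ester 10 (not isolated)
Conditions: LiN(iPr)2 (1.2 equiv), THF, −78 °C; HCO2Me (5 equiv), −78 → 0 °C; then TsCl, −78 → 0 °C
Reagents that add atoms: methyl formate, COC=O; 4-methylbenzenesulfonyl chloride, Cc1ccc(cc1)S(=O)(=O)Cl
Why: Crossed Claisen condensation of the ester enolate with methyl formate installs C5, and O-sulfonylation of the resulting β-oxo ester enolate gives a vinylogous sulfonate whose geometry is irrelevant for the following addition–elimination.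

Step 6
Reactants: 11 enol tosylate
Product: 13 methyl (1S,5S)-1-methylspiro[2-oxabicyclo[3.2.2]non-3-ene-6,2'-[1,3]dioxolane]-4-carboxylate, via alkoxide 12 (not isolated)
Conditions: Bu4NF, THF (0.01 M), 0 °C → rt
Reagents that add atoms: none
Why: Fluoride desilylation frees the tertiary alkoxide, which adds to C5 of the β-sulfonyloxy acrylate and expels tosylate (nucleophilic vinylic substitution by addition–elimination), closing ring A as the O–C5=C4 bridge across the cis-1,4 positions of the twist-boat cyclohexane and thereby fixing C3 relative to C10.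

Step 7
Reactants: 13 bridged ketal
Product: 14 methyl (1S,5S)-1-methyl-6-oxo-2-oxabicyclo[3.2.2]non-3-ene-4-carboxylate
Conditions: PPTS, acetone/H2O, 40 °C
Reagents that add atoms: water, O
Why: Mild acid-catalysed ketal hydrolysis (transketalisation to acetone) unveils C8 while the push–pull vinylogous carbonate resists dilute acid, and the β-alkoxy ketone is kept away from base.

Step 8
Reactants: 15 4-methoxybenzyl alcohol; 16 trichloroethylene
Product: 19 1-{[(E)-1,2-dichloroethenyl]oxymethyl}-4-methoxybenzene, via potassium alkoxide 17 (not isolated), via dichloroacetylene 18 (not isolated)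
Conditions: KH, THF, 0 °C; then 16, −50 °C → rt
Reagents that add atoms: none
Why: Base-induced dehydrochlorination of trichloroethylene and anti addition of the alkoxide to the resulting dichloroacetylene (addition–elimination route to 1,2-dichlorovinyl ethers) gives a storable precursor of the alkoxyacetylide.

Step 9
Reactants: 14 bicyclic keto ester; 19 dichlorovinyl ether
Product: 21 methyl (1S,5S,6R)-6-hydroxy-6-{2-[(4-methoxyphenyl)methoxy]ethynyl}-1-methyl-2-oxabicyclo[3.2.2]non-3-ene-4-carboxylate, via lithium acetylide 20 (not isolated)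
Conditions: 19, n-BuLi (2.1 equiv), THF, −78 → −40 °C; then 14, −78 °C; pH 7 buffer
Reagents that add atoms: none
Why: 1,2-Addition of a weakly basic lithium alkoxyacetylide (from elimination and chlorine–lithium exchange) to the ketone should occur on the face of C8 next to the flat, substituent-free O–C5=C4 bridge and not the face screened by the C1–C2 methylene hydrogens, which sets C8 with the two-carbon unit syn to the enol ether bridge and avoids enolisation or retro-oxa-Michael opening.

Step 10
Reactants: 21 alkynyl carbinol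
Product: 22 methyl (1S,5S,6R)-6-hydroxy-6-{(Z)-2-[(4-methoxyphenyl)methoxy]ethenyl}-1-methyl-2-oxabicyclo[3.2.2]non-3-ene-4-carboxylate
Conditions: H2 (1 atm), Pd on CaCO3 poisoned with Pb(OAc)2, quinoline, EtOAc, 0 °C
Reagents that add atoms: none
Why: Lindlar semihydrogenation adds hydrogen syn to the electron-rich ynol ether and so gives the Z enol ether only, while the trisubstituted push–pull acrylate and the benzyl ether are left alone.

Step 11
Reactants: 22 bridged divinyl carbinol
Product: 25 methyl (1R,6S,10S)-10-[(4-methoxyphenyl)methoxy]-6-methyl-8-oxo-11-oxabicyclo[4.4.1]undec-2-ene-2-carboxylate, via potassium alkoxide 23 (not isolated), via potassium enolate 24 (not isolated)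
Conditions: KH, 18-crown-6, THF, 0 °C → rt; AcOH/THF quench at −78 °C
Reagents that add atoms: none
Why: Proposed new method: the crown-ether-separated potassium alkoxide 23 donates into the C3–C8 σ* orbital and the six atoms C5=C4–C3–C8–C7=C6 undergo an anionic oxy-Cope ([3,3]-sigmatropic) shift that forms C5–C6 while C3–C8 breaks, giving the conjugated enoate and the potassium enolate 24, which is protonated cold to ketone 25. The closest known reaction type is the anionic oxy-Cope rearrangement of 2-vinylbicyclo[2.2.2]oct-5-en-2-ols, which has not been shown for an ene partner that is a vinylogous carbonate inside an oxygen-containing three-atom bridge. The single new σ bond closes ring B (the seven-membered oxepanone O–C5–C6–C7–C8–C9–C10) suprafacially at both termini through a boat six-membered transition state, and the loss of C3–C8 at the same time expands the cyclohexane to the ten-membered carbocycle, ring A being carried over unchanged. C5 becomes R because C6, held on C8, can reach only the face of C4=C5 that looks toward the C8–C9 bridge, and C6 becomes S because the Z enol ether in the enforced boat places the ether oxygen on the side of C10 and H6 outward. The step needs the [3,3] shift in preference to a [1,3] shift, to β-elimination of the C6 alkoxide and to retro-oxa-Michael opening at C10; the syn vinyl group and the rigid cage leave the boat array as the only low-energy pathway, the new enolate π system is aligned with the C5–C6 bond and not with C6–O, and the enolate is quenched at low temperature. Relief of bicyclic strain, enolate formation and conjugation of C3=C4 with the ester supply the driving force.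

Step 12
Reactants: 25 ten-membered keto ester; 5 methyl bromoacetate
Product: 27 methyl (1R,6S,9S,10S)-9-(2-methoxy-2-oxoethyl)-10-[(4-methoxyphenyl)methoxy]-6-methyl-8-oxo-11-oxabicyclo[4.4.1]undec-2-ene-2-carboxylate, via lithium enolate 26 (not isolated)
Conditions: LiN(SiMe3)2, THF, −78 °C; 5, DMPU, −78 → −40 °C
Reagents that add atoms: none
Why: Kinetic enolate alkylation should take place at C7, the CH2 not flanked by the quaternary C10, with the electrophile entering anti to the adjacent C6 ether to give the trans C6/C7 relationship, which is also the more stable one at this epimerisable centre.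

Step 13
Reactants: 27 C7-alkylated ketone
Product: 28 methyl (1R,6S,8R,9R,10S)-8-hydroxy-9-(2-methoxy-2-oxoethyl)-10-[(4-methoxyphenyl)methoxy]-6-methyl-11-oxabicyclo[4.4.1]undec-2-ene-2-carboxylate
Conditions: LiBH(s-Bu)3, THF, −78 °C; AcOH quench at −78 °C; used at once
Reagents that add atoms: none
Why: Diastereoselective ketone reduction by a hindered trialkylborohydride delivers hydride to the convex face opposite the C7 acetate arm, placing O8 cis to C11 (H7 and H8 cis), and the cold quench keeps the cis γ-hydroxy ester from lactonising onto O8.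

Step 14
Reactants: 28 C8 alcohol
Product: 29 tert-butyldimethylsilyl ether of 28 at O8
Conditions: t-BuMe2SiOTf, 2,6-lutidine, CH2Cl2, −78 → 0 °C
Reagents that add atoms: tert-butyldimethylsilyl trifluoromethanesulfonate, CC(C)(C)[Si](C)(C)OS(=O)(=O)C(F)(F)F
Why: Fast silylation with a silyl triflate and a non-nucleophilic base blocks O8 so that only O6 can later close the lactone.

Step 15
Reactants: 29 silyl ether
Product: 31 trans-fused 6,12-lactone (O8 silyl ether, C15 methyl ester), via hydroxy ester 30 (not isolated)
Conditions: DDQ, CH2Cl2/pH 7 buffer, 0 °C → rt; then PPTS, toluene, 60 °C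
Reagents that add atoms: none
Why: Oxidative cleavage of the 4-methoxybenzyl ether frees O6, and acid-catalysed lactonisation (intramolecular transesterification) of the trans γ-hydroxy ester closes ring C without touching C6 or C7, which were set in steps 11 and 12.

Step 16
Reactants: 31 lactone
Product: 35 α-methylene lactone (O8 silyl ether), via lithium lactone enolate 32 (not isolated), via Mannich base 33 (not isolated), via ammonium iodide 34 (not isolated)
Conditions: LiN(SiMe3)2, THF, −78 °C; CH2=NMe2+ I−, −78 °C → rt; MeI, MeOH, rt; NaHCO3 (aq), CH2Cl2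
Reagents that add atoms: dimethyl(methylidene)ammonium iodide, C=[N+](C)C.[I-]
Why: Eschenmoser methylenation (Mannich reaction of the lactone enolate, N-methylation, β-elimination of trimethylamine) installs the exocyclic C11 methylene, the lactone α-CH2 being the most acidic site and the enolate having no leaving group on its β-carbon.

Step 17
Reactants: 35 silylated α-methylene lactone
Product: 36 8-hydroxy α-methylene lactone
Conditions: HF·pyridine, THF/pyridine, 0 °C → rt
Reagents that add atoms: none
Why: Buffered fluoride desilylation removes the secondary silyl ether without conjugate addition to the methylene lactone or ionisation of the tertiary ether.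

Step 18
Reactants: 37 [(2R)-2-methyloxiran-2-yl]methanol
Product: 38 (2S)-2-methylbut-3-ene-1,2-diol
Conditions: Me3S+ I− (3 equiv), n-BuLi (3 equiv), THF, −10 °C; then 37, −10 °C → rt
Reagents that add atoms: trimethylsulfonium iodide, C[S+](C)C.[I-]
Why: One-carbon homologation of an epoxide to an allylic alcohol (opening of the epoxide CH2 by dimethylsulfonium methylide, then ylide-mediated β-elimination) breaks no bond at the stereocentre, and the Payne rearrangement of this lithium alkoxide is degenerate, so the configuration is carried over.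

Step 19
Reactants: 38 (2S)-2-methylbut-3-ene-1,2-diol
Product: 40 (2S)-2-hydroxy-2-methylbut-3-enoic acid, via hydroxy aldehyde 39 (not isolated)
Conditions: TEMPO (cat.), NaOCl (cat.), NaClO2, MeCN/phosphate buffer (pH 6.7), 35 °C
Reagents that add atoms: sodium chlorite, [Na+].[O-]Cl=O
Why: Oxoammonium-catalysed oxidation of the primary alcohol with chlorite as terminal oxidant gives the acid through the aldehyde, the tertiary allylic alcohol being inert.

Step 20
Reactants: 40 (2S)-2-hydroxy-2-methylbut-3-enoic acid
Product: 42 (2S)-2-methyl-2-(trimethylsilyloxy)but-3-enoyl chloride, via bis-silyl derivative 41 (not isolated)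
Conditions: Me3SiCl, pyridine, CH2Cl2, 0 °C → rt; then (COCl)2, DMF (cat.), 0 °C → rt; used crude
Reagents that add atoms: chlorotrimethylsilane, C[Si](C)(C)Cl; oxalyl chloride, ClC(=O)C(=O)Cl
Why: Silylation of both hydroxyl and carboxyl groups followed by Vilsmeier-type conversion of the silyl ester into the acid chloride gives an activated, O-protected acid with no α-hydrogen to racemise.

Step 21
Reactants: 36 8-hydroxy α-methylene lactone; 42 acid chloride
Product: 44 target CNP0325750.1, via silyl ether ester 43 (not isolated)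
Conditions: pyridine, DMAP (cat.), CH2Cl2, 0 °C → rt; then HF·pyridine, THF, 0 °C
Reagents that add atoms: none
Why: DMAP-catalysed acylation of the only free hydroxyl attaches the side chain with its preformed S centre, and fluoride cleaves the labile tertiary trimethylsilyl ether in the same flask.

**Compound list**

1 | 3-methylcyclohex-2-en-1-one | CC1=CC(=O)CCC1 | starting material
2 | (R)-3-methyl-3-(4,4,5,5-tetramethyl-1,3,2-dioxaborolan-2-yl)cyclohexan-1-one | O=C1C[C@](B2OC(C)(C)C(C)(C)O2)(C)CCC1 | intermediate
3 | (S)-3-hydroxy-3-methylcyclohexan-1-one | O=C1C[C@](O)(C)CCC1 | intermediate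
4 | (S)-3-methyl-3-(triethylsilyloxy)cyclohexan-1-one | O=C1C[C@](O[Si](CC)(CC)CC)(C)CCC1 | intermediate
5 | methyl bromoacetate | COC(=O)CBr | starting material
6 | lithium enolate of 4 (C8–OLi, C3=C8) | [Li]OC1=CCC[C@](C)(O[Si](CC)(CC)CC)C1 | intermediate
7 | methyl 2-[(1S,4S)-4-methyl-2-oxo-4-(triethylsilyloxy)cyclohexyl]acetate | O=C1C[C@@](C)(O[Si](CC)(CC)CC)CC[C@H]1CC(=O)OC | intermediate
8 | methyl 2-[(6S,9S)-9-methyl-9-(triethylsilyloxy)-1,4-dioxaspiro[4.5]decan-6-yl]acetate | O1CCOC12C[C@@](C)(O[Si](CC)(CC)CC)CC[C@H]2CC(=O)OC | intermediate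
9 | lithium ester enolate of 8 | O1CCOC12C[C@@](C)(O[Si](CC)(CC)CC)CC[C@H]2C=C(O[Li])OC | intermediate
10 | hydroxymethylene ester of 8 (formyl ester in its enol form, present in the flask as the lithium enolate) | O1CCOC12C[C@@](C)(O[Si](CC)(CC)CC)CC[C@H]2C(=CO)C(=O)OC | intermediate
11 | enol tosylate of 10 (E/Z mixture) | O1CCOC12C[C@@](C)(O[Si](CC)(CC)CC)CC[C@H]2C(=COS(=O)(=O)c3ccc(C)cc3)C(=O)OC | intermediate
12 | tetrabutylammonium tertiary alkoxide from 11 | O1CCOC12C[C@@](C)([O-])CC[C@H]2C(=COS(=O)(=O)c3ccc(C)cc3)C(=O)OC.CCCC[N+](CCCC)(CCCC)CCCC | intermediate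
13 | methyl (1S,5S)-1-methylspiro[2-oxabicyclo[3.2.2]non-3-ene-6,2'-[1,3]dioxolane]-4-carboxylate | O1CCOC13C[C@]2(C)CC[C@H]3C(C(=O)OC)=CO2 | intermediate
14 | methyl (1S,5S)-1-methyl-6-oxo-2-oxabicyclo[3.2.2]non-3-ene-4-carboxylate | O=C1C[C@]2(C)CC[C@H]1C(C(=O)OC)=CO2 | intermediate
15 | 4-methoxybenzyl alcohol | COc1ccc(CO)cc1 | starting material
16 | trichloroethylene | ClC=C(Cl)Cl | starting material
17 | potassium 4-methoxybenzyl oxide | COc1ccc(C[O-])cc1.[K+] | intermediate
18 | dichloroacetylene | ClC#CCl | intermediate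
19 | 1-{[(E)-1,2-dichloroethenyl]oxymethyl}-4-methoxybenzene | Cl/C=C(/Cl)OCc1ccc(OC)cc1 | intermediate
20 | lithium 2-[(4-methoxyphenyl)methoxy]ethynide | [Li]C#COCc1ccc(OC)cc1 | intermediate
21 | methyl (1S,5S,6R)-6-hydroxy-6-{2-[(4-methoxyphenyl)methoxy]ethynyl}-1-methyl-2-oxabicyclo[3.2.2]non-3-ene-4-carboxylate | O[C@]1(C#COCc2ccc(OC)cc2)C[C@]2(C)CC[C@H]1C(C(=O)OC)=CO2 | intermediate
22 | methyl (1S,5S,6R)-6-hydroxy-6-{(Z)-2-[(4-methoxyphenyl)methoxy]ethenyl}-1-methyl-2-oxabicyclo[3.2.2]non-3-ene-4-carboxylate | O[C@]1(/C=C\OCc2ccc(OC)cc2)C[C@]2(C)CC[C@H]1C(C(=O)OC)=CO2 | intermediate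
23 | potassium alkoxide of 22 | [K+].[O-][C@]1(/C=C\OCc2ccc(OC)cc2)C[C@]2(C)CC[C@H]1C(C(=O)OC)=CO2 | intermediate
24 | potassium enolate of 25 (C8–OK, C7=C8) | [K+].[O-]C=1C[C@]2(C)CCC=C(C(=O)OC)[C@@H](O2)[C@@H](OCc3ccc(OC)cc3)C=1 | intermediate
25 | methyl (1R,6S,10S)-10-[(4-methoxyphenyl)methoxy]-6-methyl-8-oxo-11-oxabicyclo[4.4.1]undec-2-ene-2-carboxylate | O=C1C[C@]2(C)CCC=C(C(=O)OC)[C@@H](O2)[C@@H](OCc3ccc(OC)cc3)C1 | intermediate
26 | lithium enolate of 25 (C8–OLi, C7=C8) | [Li]OC=1C[C@]2(C)CCC=C(C(=O)OC)[C@@H](O2)[C@@H](OCc3ccc(OC)cc3)C=1 | intermediate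
27 | methyl (1R,6S,9S,10S)-9-(2-methoxy-2-oxoethyl)-10-[(4-methoxyphenyl)methoxy]-6-methyl-8-oxo-11-oxabicyclo[4.4.1]undec-2-ene-2-carboxylate | O=C1C[C@]2(C)CCC=C(C(=O)OC)[C@@H](O2)[C@@H](OCc3ccc(OC)cc3)[C@@H]1CC(=O)OC | intermediate
28 | methyl (1R,6S,8R,9R,10S)-8-hydroxy-9-(2-methoxy-2-oxoethyl)-10-[(4-methoxyphenyl)methoxy]-6-methyl-11-oxabicyclo[4.4.1]undec-2-ene-2-carboxylate | O[C@@H]1C[C@]2(C)CCC=C(C(=O)OC)[C@@H](O2)[C@@H](OCc3ccc(OC)cc3)[C@@H]1CC(=O)OC | intermediate
29 | O8 tert-butyldimethylsilyl ether of 28 | CC(C)(C)[Si](C)(C)O[C@@H]1C[C@]2(C)CCC=C(C(=O)OC)[C@@H](O2)[C@@H](OCc3ccc(OC)cc3)[C@@H]1CC(=O)OC | intermediate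
30 | C6 hydroxy ester (29 without the 4-methoxybenzyl group) | CC(C)(C)[Si](C)(C)O[C@@H]1C[C@]2(C)CCC=C(C(=O)OC)[C@@H](O2)[C@@H](O)[C@@H]1CC(=O)OC | intermediate
31 | trans-fused 6,12-lactone, O8 silyl ether, C11 methylene still CH2 | CC(C)(C)[Si](C)(C)O[C@@H]1C[C@]2(C)CCC=C(C(=O)OC)[C@@H](O2)[C@H]2OC(=O)C[C@@H]21 | intermediate
32 | lithium enolate of lactone 31 | CC(C)(C)[Si](C)(C)O[C@@H]1C[C@]2(C)CCC=C(C(=O)OC)[C@@H](O2)[C@H]2OC(O[Li])=C[C@@H]21 | intermediate
33 | C11 dimethylaminomethyl lactone (Mannich base, C11 epimers) | CC(C)(C)[Si](C)(C)O[C@@H]1C[C@]2(C)CCC=C(C(=O)OC)[C@@H](O2)[C@H]2OC(=O)C(CN(C)C)[C@@H]21 | intermediate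
34 | trimethylammonium iodide of 33 | CC(C)(C)[Si](C)(C)O[C@@H]1C[C@]2(C)CCC=C(C(=O)OC)[C@@H](O2)[C@H]2OC(=O)C(C[N+](C)(C)C)[C@@H]21.[I-] | intermediate
35 | α-methylene 6,12-lactone, O8 silyl ether | CC(C)(C)[Si](C)(C)O[C@@H]1C[C@]2(C)CCC=C(C(=O)OC)[C@@H](O2)[C@H]2OC(=O)C(=C)[C@@H]21 | intermediate
36 | 8-hydroxy α-methylene 6,12-lactone | O[C@@H]1C[C@]2(C)CCC=C(C(=O)OC)[C@@H](O2)[C@H]2OC(=O)C(=C)[C@@H]21 | intermediate
37 | [(2R)-2-methyloxiran-2-yl]methanol | C[C@@]1(CO)CO1 | starting material
38 | (2S)-2-methylbut-3-ene-1,2-diol | C=C[C@](C)(O)CO | intermediate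
39 | (2S)-2-hydroxy-2-methylbut-3-enal | C=C[C@](C)(O)C=O | intermediate
40 | (2S)-2-hydroxy-2-methylbut-3-enoic acid | C=C[C@](C)(O)C(=O)O | intermediate
41 | trimethylsilyl (2S)-2-methyl-2-(trimethylsilyloxy)but-3-enoate | C=C[C@](C)(O[Si](C)(C)C)C(=O)O[Si](C)(C)C | intermediate
42 | (2S)-2-methyl-2-(trimethylsilyloxy)but-3-enoyl chloride | C=C[C@](C)(O[Si](C)(C)C)C(=O)Cl | intermediate
43 | O-trimethylsilyl ether of the target (side-chain tertiary oxygen) | C=C[C@](C)(O[Si](C)(C)C)C(=O)O[C@@H]1C[C@]2(C)CCC=C(C(=O)OC)[C@@H](O2)[C@H]2OC(=O)C(=C)[C@@H]21 | intermediate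
44 | CNP0325750.1 (C5 R, C6 S, C7 R, C8 R, C10 S, side chain 2S) | C=C[C@](C)(O)C(=O)O[C@@H]1C[C@]2(C)CCC=C(C(=O)OC)[C@@H](O2)[C@H]2OC(=O)C(=C)[C@@H]21 | target

**Step count and risks**

Total steps: 21. Longest linear sequence: 17 (steps 1–7, 9–17 and 21).

Steps most likely to fail:

1. Step 11 (proposed new method). The alkoxide may not rearrange, or the enolate may lose the C6 alkoxide by β-elimination or open the ether at C10 before it is quenched. Fallback with known reaction types, from 14 back to 25: the two bond changes are made one after the other by radical steps inside the same cage.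
   - A Reformatsky reaction of 14 with allyl bromoacetate and Zn (addition again syn to the enol ether bridge) should give the β-hydroxy allyl ester F1.
   - Pd(PPh3)4 with morpholine frees the β-hydroxy acid F2, and PhSeSePh with PBu3 converts it into the Se-phenyl selenoester F3.
   - (Me3Si)3SiH and AIBN generate the acyl radical, which adds to C5 of the vinylogous carbonate (six-membered closure at the alkoxy-bearing carbon, the usual site of radical attack on β-alkoxyacrylates) on the face held by the tether, giving the tricyclic hydroxy ketone F4.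
   - NaBH4 should attack the C6 ketone from the open face, away from the C9–C10–O wall, to give the diol F5 with the C6 oxygen as required; 4-methoxybenzyl trichloroacetimidate with catalytic La(OTf)3 then protects the secondary alcohol as the ether F6.
   - Alkoxy-radical β-scission of the tertiary C8 alcohol (PhI(OAc)2, I2, visible light) breaks C3–C8 with release of cage strain and gives the C8 ketone as the C3 iodide F7; DBU eliminates HI toward the ester and the route is rejoined at 25.

2. Step 6. Ring closure to the bridged seven-membered enol ether may lose out to intermolecular substitution or to attack of fluoride or alkoxide at sulfur. Fallback from 10 back to 13: the hydroxymethylene ester 10 is isolated after acidic work-up in place of being tosylated, HF·pyridine removes the silyl group to give the hydroxy enol F8, and PPTS in benzene over 4 Å molecular sieves closes the enol ether by acid-catalysed hemiacetal formation and dehydration to 13.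

3. Step 12. Deprotonation may occur at C9, the C7 enolate may eliminate the C6 ether on warming, or the electrophile may enter on the wrong face. Fallback from 22 directly to 27: the enolate 24 produced regiospecifically by the rearrangement of step 11 is not protonated but alkylated in the same flask with 5 at −78 °C, which removes the separate deprotonation; no new compound is formed.

**Further compounds**

F1 | step 11 | methyl (1S,5S,6S)-6-hydroxy-1-methyl-6-[2-oxo-2-(prop-2-enyloxy)ethyl]-2-oxabicyclo[3.2.2]non-3-ene-4-carboxylate | O[C@]1(CC(=O)OCC=C)C[C@]2(C)CC[C@H]1C(C(=O)OC)=CO2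
F2 | step 11 | 2-[(1S,5S,6S)-6-hydroxy-4-(methoxycarbonyl)-1-methyl-2-oxabicyclo[3.2.2]non-3-en-6-yl]acetic acid | O[C@]1(CC(=O)O)C[C@]2(C)CC[C@H]1C(C(=O)OC)=CO2
F3 | step 11 | Se-phenyl selenoester of F2 | O[C@]1(CC(=O)[Se]c3ccccc3)C[C@]2(C)CC[C@H]1C(C(=O)OC)=CO2
F4 | step 11 | tricyclic hydroxy ketone (C5–C6 bond formed, C6 ketone, C8 tertiary alcohol, C4 epimers) | O[C@]14C[C@]2(C)CC[C@H]1C(C(=O)OC)[C@@H](O2)C(=O)C4
F5 | step 11 | tricyclic diol (C6 secondary alcohol, C8 tertiary alcohol) | O[C@]14C[C@]2(C)CC[C@H]1C(C(=O)OC)[C@@H](O2)[C@@H](O)C4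
F6 | step 11 | C6 4-methoxybenzyl ether of F5 | O[C@]14C[C@]2(C)CC[C@H]1C(C(=O)OC)[C@@H](O2)[C@@H](OCc5ccc(OC)cc5)C4
F7 | step 11 | 3-iodo-3,4-dihydro derivative of 25 (C3 iodide, C4 H, epimer mixture) | O=C1C[C@]2(C)CCC(I)C(C(=O)OC)[C@@H](O2)[C@@H](OCc3ccc(OC)cc3)C1
F8 | step 6 | methyl 3-hydroxy-2-[(6S,9S)-9-hydroxy-9-methyl-1,4-dioxaspiro[4.5]decan-6-yl]prop-2-enoate | O1CCOC12C[C@@](C)(O)CC[C@H]2C(=CO)C(=O)OC
F0 | step 12 | none | none
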